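**Retrosynthetic overview**

1. The target is (−)-epiafzelechin 3-O-gallate-(4β→6)-(−)-epicatechin 3-O-gallate. The last cuts are thirteen O-benzyl groups and a lower C8 bromine (hydrogenolysis), then the upper gallate ester (acylation of the upper C3 hydroxyl).
2. Key cut: the O1–C2 bond of the upper pyran (ring C). The strategy rests on C2 of this ring, a benzylic ether carbon that carries ring B and lies cis to the C3 oxygen. That array arises when the ring A phenol oxygen opens a C2–C3 cis-epoxide at C2 with inversion (6-endo), the epoxide oxygen becoming the C3 hydroxyl.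
3. The cis-epoxide comes from a (Z)-1,1,3-triarylpropene by catalyst-controlled dioxirane epoxidation, and the Z-alkene from the 1,1,3-triarylpropyne by semi-hydrogenation.
4. The propyne is cut at C4–C4a: Friedel–Crafts propargylation of 3,5-bis(benzyloxy)phenol (ring A) by a propargylic cation on lower C6, under a chiral phosphoric acid, sets C4. The lower unit comes from (−)-epicatechin by benzylation, C8 bromination (directs the next substitution to C6 and caps the ring), galloylation, C6 formylation and alkynylation.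
5. Ring order: both rings of the lower flavan come intact from epicatechin; the only ring formed is the upper pyran, in step 11.

Key step: step 11

**Remarks on the chemistry**

- Upper-unit atoms carry flavan numbers also in open-chain compounds (C2 bears ring B, C3 is the middle carbon, C4 the diarylmethine); "lower" marks atoms of the epicatechin unit. The CIP label at C4 changes with the ring A O-substituent and the lower C8 bromine although the geometry does not; the SMILES is binding.
- The C2–C3–C4 chain is brought in as an arylpropargyl unit. Benzylidenation of a 4-aryl-chroman-2-ol would place an extra CH2 between C4 and the double bond.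
- The lower C3 oxygen carries its final tri-O-benzylgalloyl ester from step 3 on. The lower C8 bromine is a spectator removed in the last step.
- Assumption: 3,4,5-tris(benzyloxy)benzoyl chloride, 3,5-bis(benzyloxy)phenol and 1-(benzyloxy)-4-ethynylbenzene are purchasable.

**Route**

Step 1
Reactants: 1 (−)-epicatechin
Product: 2 5,7,3',4'-tetra-O-benzyl-(−)-epicatechin
Conditions: BnBr (4.4 equiv), K2CO3, DMF, 0 °C → rt
Reagents that add atoms: benzyl bromide, BrCc1ccccc1
Why: Williamson etherification of the four phenols under carbonate base leaves the secondary C3 alcohol free; lower C2 and C3 (both R) come from the chiral pool and are not touched again.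

Step 2
Reactants: 2 5,7,3',4'-tetra-O-benzyl-(−)-epicatechin
Product: 3 8-bromo-5,7,3',4'-tetra-O-benzyl-(−)-epicatechin
Conditions: NBS (1.0 equiv), CH2Cl2, −78 → 0 °C
Reagents that add atoms: N-bromosuccinimide, O=C1CCC(=O)N1Br
Why: Electrophilic aromatic bromination with one equivalent at low temperature should go to C8, the most reactive site of the 5,7-dialkoxy ring of benzylated flavan-3-ols; the bromine later steers substitution to C6 and keeps this ring from capturing cations.

Step 3
Reactants: 3 8-bromo-5,7,3',4'-tetra-O-benzyl-(−)-epicatechin; 4 3,4,5-tris(benzyloxy)benzoyl chloride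
Product: 5 8-bromo-5,7,3',4'-tetra-O-benzyl-(−)-epicatechin 3-O-[3,4,5-tris(benzyloxy)benzoate]
Conditions: Et3N, DMAP (cat.), CH2Cl2, rt
Reagents that add atoms: none
Why: DMAP-catalysed acylation of the C3 alcohol by the acid chloride installs the lower gallate in benzyl-protected form, as a group that should survive every later step.

Step 4
Reactants: 5 8-bromo-5,7,3',4'-tetra-O-benzyl-(−)-epicatechin 3-O-[3,4,5-tris(benzyloxy)benzoate]
Product: 7 6-formyl derivative of 5 (aldehyde on lower C6), via C6 dimethyliminium chloride 6 (not isolated)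
Conditions: POCl3, DMF, 0 → 60 °C; aq. NaOAc
Reagents that add atoms: N,N-dimethylformamide, CN(C)C=O; water, O
Why: Vilsmeier–Haack formylation should attack C6, the only unsubstituted carbon of the trioxygenated ring once C8 is brominated, the dialkoxy B ring and the ester-deactivated gallate ring being far less nucleophilic; hydrolysis of the iminium salt gives the aldehyde.

Step 5
Reactants: 7 6-formyl lower unit; 8 1-(benzyloxy)-4-ethynylbenzene
Product: 10 lower unit bearing 1-hydroxy-3-(4-benzyloxyphenyl)prop-2-yn-1-yl at C6 (both carbinol epimers), via lithium (4-benzyloxyphenyl)acetylide 9 (not isolated)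
Conditions: 8 (1.5 equiv), n-BuLi (1.4 equiv), THF, −78 °C; then 7, −78 → −40 °C; aq. NH4Cl
Reagents that add atoms: none
Why: 1,2-Addition of the lithium acetylide to the aldehyde at low temperature is much faster than attack on the hindered aryl ester, and keeping the alkyne in excess over n-BuLi avoids bromine–lithium exchange; the carbinol configuration is irrelevant because this centre is ionised in step 6.

Step 6
Reactants: 10 lower-unit propargylic alcohol; 11 3,5-bis(benzyloxy)phenol
Product: 12 (4R)-triarylpropyne: C4 carries ring A [2-hydroxy-4,6-bis(benzyloxy)phenyl] and lower C6, and the alkyne ends in ring B (4-benzyloxyphenyl)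
Conditions: TRIP [3,3'-bis(2,4,6-triisopropylphenyl)-1,1'-binaphthyl-2,2'-diyl hydrogen phosphate] (10 mol %, the enantiomer that gives the (4R) product), 11 (4 equiv), 4 Å MS, CH2Cl2, −30 → 0 °C
Reagents that add atoms: none
Why: Proposed new method: an SN1 Friedel–Crafts propargylation under ion-pair control, in which the chiral phosphoric acid ionises the doubly stabilised carbinol (trioxygenated aryl plus arylalkynyl) to a cation paired with the chiral phosphate, whose P=O hydrogen-bonds the phenol OH and delivers the ortho carbon (less hindered than the para carbon between two benzyloxy groups) to one face of the cation, which sets C4; the sense of induction cannot be predicted with confidence and decides which acid antipode is used, attack at the propargylic carbon and not at the alkyne terminus is expected as for 1,3-diarylpropargyl cations, the lower ring cannot self-condense because C8 is brominated, and excess 11 suppresses double alkylation; the closest known reaction type is the chiral phosphoric acid-catalysed ortho-alkylation of phenols and naphthols by quinone methides and related stabilised benzylic cations, the achiral acid-catalysed propargylation of phenols being long known.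

Step 7
Reactants: 12 (4R)-triarylpropyne with free ring A phenol
Product: 13 ring A tert-butyldimethylsilyl ether of 12 (C4 now labelled S, same geometry)
Conditions: TBSCl, imidazole, DMF, rt
Reagents that add atoms: tert-butyldimethylsilyl chloride, CC(C)(C)[Si](C)(C)Cl
Why: Silylation of the only free OH protects the ring A phenol from oxidation and from premature epoxide opening in steps 8 and 9.

Step 8
Reactants: 13 silyl-protected triarylpropyne
Product: 14 (Z)-1,1,3-triarylpropene (C4 S, silyl ether)
Conditions: H2 (1 atm), Pd/CaCO3 poisoned with Pb(OAc)2 (Lindlar catalyst), quinoline, EtOAc, rt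
Reagents that add atoms: none
Why: Lindlar semi-hydrogenation adds H2 syn to the alkyne and should stop at the Z-alkene, leaving benzyl ethers, the aryl bromide and the C4 stereocentre untouched.

Step 9
Reactants: 14 (Z)-1,1,3-triarylpropene
Product: 15 cis-(2S,3R)-epoxide of 14 (C4 S, silyl ether)
Conditions: L-glucose-derived enantiomer of the Shi N-(4-tolyl)oxazolidinone ketone (0.3 equiv), Oxone (2KHSO5·KHSO4·K2SO4), K2CO3, Bu4NHSO4, DME/CH2(OMe)2–K2CO3/AcOH buffer pH 8, −10 °C
Reagents that add atoms: potassium peroxymonosulfate (KHSO5), [K+].[O-]S(=O)(=O)OO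
Why: Shi epoxidation transfers oxygen from the chiral dioxirane in a concerted, stereospecific way that keeps the cis geometry, and the catalyst antipode (opposite to the D-glucose-derived ketone, which gives (1R,2S)-oxides from cis-β-methylstyrene) is chosen to make C2 (S) and C3 (R), while the pH 8 buffer protects the acid-labile epoxide.

Step 10
Reactants: 15 silyl-protected cis-epoxide
Product: 16 cis-(2S,3R)-epoxide with free ring A phenol (C4 R by label, same geometry)
Conditions: Bu4NF/AcOH (1:1, 1.2 equiv), THF, −20 °C; cold pH 7 buffer; crude used at once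
Reagents that add atoms: none
Why: Fluoride cleaves the aryl silyl ether faster than anything else present, and acetic acid protonates the phenoxide so that no base-mediated 5-exo opening should occur before step 11.

Step 11
Reactants: 16 free-phenol cis-epoxide
Product: 17 benzyl-protected dimer (2R,3R,4R by label; 2,3-cis-3,4-trans, 4β→6) with free upper C3 hydroxyl, lower tri-O-benzylgallate and lower C8 bromine
Conditions: camphorsulfonic acid (0.1 equiv), CH2Cl2, −40 → −20 °C; Et3N quench
Reagents that add atoms: none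
Why: Camphorsulfonic acid hydrogen-bonds and protonates the epoxide oxygen, the C2–O bond lengthens because C2 is benzylic to the 4-benzyloxyphenyl ring, and the ring A phenol oxygen attacks C2 from the side opposite the departing oxygen, forming O1–C2 and leaving the former epoxide oxygen as the C3 hydroxyl. The closest known reaction is the acid-catalysed cyclisation of 1-aryl-3-(2-hydroxyaryl)propene oxides to flavan-3-ols, a π-activated endo-selective epoxide opening. The pyran closes in the 6-endo-tet mode; 5-exo attack at C3 is disfavoured because positive charge builds only at benzylic C2 and C3 is shielded by the neighbouring diarylmethine C4. The new centre C2 is set by inversion of the (2S) epoxide carbon to (2R), C3 keeps the (R) configuration written in step 9 and C4 is untouched, so the cis-epoxide maps onto the 2,3-cis-3,4-trans array. The step needs endo regioselectivity and clean inversion without a free benzylic cation; the aryl bias at C2, a catalytic weak acid, a non-polar solvent and low temperature should secure both.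

Step 12
Reactants: 17 dimer with free upper C3 hydroxyl; 4 3,4,5-tris(benzyloxy)benzoyl chloride
Product: 18 fully benzylated lower-C8-bromo bis-gallate
Conditions: 4 (3 equiv), Et3N, DMAP, CH2Cl2, rt → 40 °C
Reagents that add atoms: none
Why: DMAP-catalysed acylation with excess acid chloride should esterify the hindered axial C3 alcohol without touching any stereocentre.

Step 13
Reactants: 18 fully benzylated bis-gallate
Product: 19 target, (−)-epiafzelechin 3-O-gallate-(4β→6)-(−)-epicatechin 3-O-gallate
Conditions: H2 (1 atm), Pd(OH)2/C, NaOAc (1.2 equiv), THF/MeOH/H2O, rt, degassed solvents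
Reagents that add atoms: none
Why: Hydrogenolysis over Pd(OH)2/C should cleave the thirteen benzyl ethers and reduce the aryl C–Br bond in one operation, with NaOAc taking up HBr so that the acid-labile interflavan bond survives.

**Compound list**

1 | (−)-epicatechin | O[C@@H]1Cc2c(O)cc(O)cc2O[C@@H]1c1ccc(O)c(O)c1 | starting material
2 | 5,7,3',4'-tetra-O-benzyl-(−)-epicatechin (2R,3R) | O[C@@H]1Cc2c(OCc9ccccc9)cc(OCc9ccccc9)cc2O[C@@H]1c1ccc(OCc9ccccc9)c(OCc9ccccc9)c1 | intermediate
3 | 8-bromo-5,7,3',4'-tetra-O-benzyl-(−)-epicatechin | O[C@@H]1Cc2c(OCc9ccccc9)cc(OCc9ccccc9)c(Br)c2O[C@@H]1c1ccc(OCc9ccccc9)c(OCc9ccccc9)c1 | intermediate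
4 | 3,4,5-tris(benzyloxy)benzoyl chloride | O=C(Cl)c1cc(OCc9ccccc9)c(OCc9ccccc9)c(OCc9ccccc9)c1 | starting material
5 | 8-bromo-5,7,3',4'-tetra-O-benzyl-(−)-epicatechin 3-O-[3,4,5-tris(benzyloxy)benzoate] | O=C(O[C@@H]1Cc2c(OCc9ccccc9)cc(OCc9ccccc9)c(Br)c2O[C@@H]1c1ccc(OCc9ccccc9)c(OCc9ccccc9)c1)c5cc(OCc9ccccc9)c(OCc9ccccc9)c(OCc9ccccc9)c5 | intermediate
6 | C6 N,N-dimethyliminium chloride of 5 | C[N+](C)=Cc2c(OCc9ccccc9)c(Br)c3c(c2OCc9ccccc9)C[C@@H](OC(=O)c5cc(OCc9ccccc9)c(OCc9ccccc9)c(OCc9ccccc9)c5)[C@@H](c7ccc(OCc9ccccc9)c(OCc9ccccc9)c7)O3.[Cl-] | intermediate (not isolated)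
7 | 6-formyl derivative of 5 | O=Cc2c(OCc9ccccc9)c(Br)c3c(c2OCc9ccccc9)C[C@@H](OC(=O)c5cc(OCc9ccccc9)c(OCc9ccccc9)c(OCc9ccccc9)c5)[C@@H](c7ccc(OCc9ccccc9)c(OCc9ccccc9)c7)O3 | intermediate
8 | 1-(benzyloxy)-4-ethynylbenzene | C#Cc1ccc(OCc2ccccc2)cc1 | starting material
9 | lithium (4-benzyloxyphenyl)acetylide | [Li]C#Cc1ccc(OCc2ccccc2)cc1 | intermediate (not isolated)
10 | lower unit with 1-hydroxy-3-(4-benzyloxyphenyl)prop-2-yn-1-yl at C6, both carbinol epimers | OC(C#Cc6ccc(OCc9ccccc9)cc6)c2c(OCc9ccccc9)c(Br)c3c(c2OCc9ccccc9)C[C@@H](OC(=O)c5cc(OCc9ccccc9)c(OCc9ccccc9)c(OCc9ccccc9)c5)[C@@H](c7ccc(OCc9ccccc9)c(OCc9ccccc9)c7)O3 | intermediate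
11 | 3,5-bis(benzyloxy)phenol | Oc1cc(OCc2ccccc2)cc(OCc2ccccc2)c1 | starting material
12 | (4R)-triarylpropyne, free ring A phenol | Oc4cc(OCc9ccccc9)cc(OCc9ccccc9)c4[C@H](c2c(OCc9ccccc9)c(Br)c3c(c2OCc9ccccc9)C[C@@H](OC(=O)c5cc(OCc9ccccc9)c(OCc9ccccc9)c(OCc9ccccc9)c5)[C@@H](c7ccc(OCc9ccccc9)c(OCc9ccccc9)c7)O3)C#Cc6ccc(OCc9ccccc9)cc6 | intermediate
13 | ring A TBS ether of 12 (C4 S by label) | CC(C)(C)[Si](C)(C)Oc4cc(OCc9ccccc9)cc(OCc9ccccc9)c4[C@H](c2c(OCc9ccccc9)c(Br)c3c(c2OCc9ccccc9)C[C@@H](OC(=O)c5cc(OCc9ccccc9)c(OCc9ccccc9)c(OCc9ccccc9)c5)[C@@H](c7ccc(OCc9ccccc9)c(OCc9ccccc9)c7)O3)C#Cc6ccc(OCc9ccccc9)cc6 | intermediate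
14 | (Z)-1,1,3-triarylpropene, TBS ether (C4 S) | CC(C)(C)[Si](C)(C)Oc4cc(OCc9ccccc9)cc(OCc9ccccc9)c4[C@H](c2c(OCc9ccccc9)c(Br)c3c(c2OCc9ccccc9)C[C@@H](OC(=O)c5cc(OCc9ccccc9)c(OCc9ccccc9)c(OCc9ccccc9)c5)[C@@H](c7ccc(OCc9ccccc9)c(OCc9ccccc9)c7)O3)/C=C\c6ccc(OCc9ccccc9)cc6 | intermediate
15 | cis-(2S,3R)-epoxide, TBS ether (C4 S) | CC(C)(C)[Si](C)(C)Oc4cc(OCc9ccccc9)cc(OCc9ccccc9)c4[C@H](c2c(OCc9ccccc9)c(Br)c3c(c2OCc9ccccc9)C[C@@H](OC(=O)c5cc(OCc9ccccc9)c(OCc9ccccc9)c(OCc9ccccc9)c5)[C@@H](c7ccc(OCc9ccccc9)c(OCc9ccccc9)c7)O3)[C@H]1O[C@H]1c6ccc(OCc9ccccc9)cc6 | intermediate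
16 | cis-(2S,3R)-epoxide with free ring A phenol (C4 R by label); key-step precursor | Oc4cc(OCc9ccccc9)cc(OCc9ccccc9)c4[C@H](c2c(OCc9ccccc9)c(Br)c3c(c2OCc9ccccc9)C[C@@H](OC(=O)c5cc(OCc9ccccc9)c(OCc9ccccc9)c(OCc9ccccc9)c5)[C@@H](c7ccc(OCc9ccccc9)c(OCc9ccccc9)c7)O3)[C@H]1O[C@H]1c6ccc(OCc9ccccc9)cc6 | intermediate
17 | benzyl-protected dimer, free upper C3 hydroxyl, lower gallate, lower C8 bromine (2R,3R,4R by label); key-step product | O[C@@H]1[C@@H](c2c(OCc9ccccc9)c(Br)c3c(c2OCc9ccccc9)C[C@@H](OC(=O)c5cc(OCc9ccccc9)c(OCc9ccccc9)c(OCc9ccccc9)c5)[C@@H](c7ccc(OCc9ccccc9)c(OCc9ccccc9)c7)O3)c4c(OCc9ccccc9)cc(OCc9ccccc9)cc4O[C@@H]1c6ccc(OCc9ccccc9)cc6 | intermediate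
18 | fully benzylated lower-C8-bromo bis-gallate | O=C(O[C@@H]1[C@@H](c2c(OCc9ccccc9)c(Br)c3c(c2OCc9ccccc9)C[C@@H](OC(=O)c5cc(OCc9ccccc9)c(OCc9ccccc9)c(OCc9ccccc9)c5)[C@@H](c7ccc(OCc9ccccc9)c(OCc9ccccc9)c7)O3)c4c(OCc9ccccc9)cc(OCc9ccccc9)cc4O[C@@H]1c6ccc(OCc9ccccc9)cc6)c8cc(OCc9ccccc9)c(OCc9ccccc9)c(OCc9ccccc9)c8 | intermediate
19 | (−)-epiafzelechin 3-O-gallate-(4β→6)-(−)-epicatechin 3-O-gallate (upper 2R,3R,4S; lower 2R,3R) | O=C(O[C@@H]1[C@@H](c2c(O)cc3c(c2O)C[C@@H](OC(=O)c2cc(O)c(O)c(O)c2)[C@@H](c2ccc(O)c(O)c2)O3)c2c(O)cc(O)cc2O[C@@H]1c1ccc(O)cc1)c1cc(O)c(O)c(O)c1 | target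

Total step count: 13. Longest linear sequence: 13 steps (1 → 19).

**Steps most likely to fail**

1. Step 6 (carries the label). The ion pair may discriminate the two faces of the cation poorly, so that both C4 epimers form. The cation may also be captured at the alkyne terminus (allene) or para to the phenol OH. The fallback uses known chemistry and a different bond construction (C4–C3 instead of C4–C4a); it sets out from aldehyde 7 and phenol 11. The bromomagnesium phenoxide of 11 (EtMgBr, toluene) adds to 7 ortho-specifically through the magnesium chelate to give the ortho-hydroxybenzhydrol F1. Alkyne 8 is converted (n-BuLi, B(OMe)3, then KHF2) into potassium (4-benzyloxyphenyl)ethynyltrifluoroborate F2. HBF4·OEt2 in MeCN at 0 °C ionises F1 and the alkynyl group is transferred from boron to C4, which can give neither the allene nor the para isomer. Face control is given up: 12 forms together with the C4 epimer of 12 F3. The two are diastereomers because the lower unit is enantiopure, and they are separated by chromatography. The route is rejoined at 12.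

2. Step 11 (key step). The phenol may attack C3 in the 5-exo mode. C2 may ionise to a free benzylic cation, with loss of the cis relationship or a hydride shift to a ketone. The fallback bypasses the epoxide and sets out from Z-alkene 14. Dihydroxylation (K2OsO2(OH)4, N-methylmorpholine N-oxide, acetone/H2O, with the DHQD- or DHQ-IND cinchona ligand that serves the face used in step 9) gives the erythro-(2S,3R)-diol silyl ether F4. Bu4NF/AcOH frees the phenol to give the erythro-triol F5. A Mitsunobu reaction (PPh3, DIAD, THF, 0 °C) then lets the phenol displace the activated benzylic C2 hydroxyl with inversion. The route is rejoined at 17.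

3. Step 9. Oxygen transfer to the hindered Z-alkene may be slow, so that the ketone catalyst decomposes and the electron-rich rings are oxidised, or the face selectivity may be low. The fallback changes from dioxirane to metal-oxo transfer (Jacobsen–Katsuki epoxidation) and sets out from 14. It uses (S,S)-[N,N'-bis(3,5-di-tert-butylsalicylidene)cyclohexane-1,2-diaminato]MnCl with m-CPBA and N-methylmorpholine N-oxide in CH2Cl2 at −78 °C. This catalyst antipode gives the (1S,2R) series from indene and cis-β-methylstyrene. Some trans-epoxide from the stepwise pathway would have to be removed. The route is rejoined at 15 with no new compound.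

**Further compounds**

F1 | step 6 | ortho-hydroxybenzhydrol from 11 and 7 (carbinol epimers) | Oc4cc(OCc9ccccc9)cc(OCc9ccccc9)c4C(O)c2c(OCc9ccccc9)c(Br)c3c(c2OCc9ccccc9)C[C@@H](OC(=O)c5cc(OCc9ccccc9)c(OCc9ccccc9)c(OCc9ccccc9)c5)[C@@H](c7ccc(OCc9ccccc9)c(OCc9ccccc9)c7)O3
F2 | step 6 | potassium (4-benzyloxyphenyl)ethynyltrifluoroborate | [K+].F[B-](F)(F)C#Cc1ccc(OCc2ccccc2)cc1
F3 | step 6 | C4 epimer of 12 (4S) | Oc4cc(OCc9ccccc9)cc(OCc9ccccc9)c4[C@@H](c2c(OCc9ccccc9)c(Br)c3c(c2OCc9ccccc9)C[C@@H](OC(=O)c5cc(OCc9ccccc9)c(OCc9ccccc9)c(OCc9ccccc9)c5)[C@@H](c7ccc(OCc9ccccc9)c(OCc9ccccc9)c7)O3)C#Cc6ccc(OCc9ccccc9)cc6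
F4 | step 11 | erythro-(2S,3R)-diol, ring A TBS ether | CC(C)(C)[Si](C)(C)Oc4cc(OCc9ccccc9)cc(OCc9ccccc9)c4[C@H](c2c(OCc9ccccc9)c(Br)c3c(c2OCc9ccccc9)C[C@@H](OC(=O)c5cc(OCc9ccccc9)c(OCc9ccccc9)c(OCc9ccccc9)c5)[C@@H](c7ccc(OCc9ccccc9)c(OCc9ccccc9)c7)O3)[C@@H](O)[C@@H](O)c6ccc(OCc9ccccc9)cc6
F5 | step 11 | erythro-(2S,3R)-triol with free ring A phenol | Oc4cc(OCc9ccccc9)cc(OCc9ccccc9)c4[C@H](c2c(OCc9ccccc9)c(Br)c3c(c2OCc9ccccc9)C[C@@H](OC(=O)c5cc(OCc9ccccc9)c(OCc9ccccc9)c(OCc9ccccc9)c5)[C@@H](c7ccc(OCc9ccccc9)c(OCc9ccccc9)c7)O3)[C@@H](O)[C@@H](O)c6ccc(OCc9ccccc9)cc6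
F0 | step 9 | none | none
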